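## Structural features

The target is a chain of four benzene rings. Ring A (guaiacyl, free phenol) is joined to ring B (syringyl) through an arylglycerol β-aryl ether unit, ring B to ring C (syringyl) through a second unit of the same kind, and ring C sits on C2 of a 2,3-dihydrobenzofuran whose benzo ring is ring D. Ring D carries a methoxy group at C7 and an (E)-propenal at C5; C3 carries a hydroxymethyl group. The six stereocentres form three adjacent pairs: C2/C3 of the dihydrofuran (trans, 2R,3S) and, in each glycerol unit, the benzylic carbinol (R) next to the aryloxy carbon (S), the erythro relation. Each pair is separated from the next by an aromatic ring, so no pair can direct another. The fragile groups are the enal, the benzylic carbinols para to oxygen (they ionise in acid and give quinone methides once the para phenol is free and the benzylic oxygen is a leaving group), the benzylic C2–O bond and the phenol. The real difficulty is absolute control over three remote pairs, above all the erythro relation, which a closed-transition-state glycolate aldol does not give directly. The key step uses the fact that C3 is bonded to C3a of ring D, to C2 and to an oxygenated CH2: this is what remains when a radical at C3a adds to the internal carbon of a vinyl group on C2 and the terminal carbon takes up oxygen.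

## Logic of the disconnections

31 to 30: the C=C bond of the propenal is cut. The enal is the group least able to survive hydride, zinc or boron reagents, so it is made last. Two carbons then come from an ylide and ring D only has to carry a formyl group. The forward olefination must tolerate a free phenol and five hydroxyl groups, give the E alkene and stop after one homologation.

30 to 28 to 27: no skeletal bond is cut. The N–O bond of an aminooxy group, two acetals and one aryl silyl ether are restored. This keeps the formyl group, the B–C diol, the C3 hydroxymethyl group and the ring A phenol masked until all enolate, Mitsunobu and hydride chemistry is over. The unmasking must be mild enough for two benzylic carbinols.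

27 to 21 and 23 (through 25 and 26): the bond between the carbinol carbon and the aryloxy carbon of the A–B unit is cut, and the carbinol is inverted in the retrosynthetic sense. Ring A then arrives as a simple aldehyde and the aryloxy carbon as a glycolyl imide. The auxiliary must set both centres with no help from the rest of the molecule. The syn (threo) aldol product must then be inverted at the carbinol with clean SN2 character to reach erythro.

21 to 19 and 12, and 19 to 18: the O–CH2 bond on ring B is cut and the B–C diol is tied as an acetonide. The glycolyl unit with its auxiliary is attached by phenol alkylation. The ring B phenol must be released, and the diol must be masked before boron triflate and Mitsunobu reagents are used again.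

18 to 14 and 2 (through 16 and 17): the same aldol, inversion and reduction logic builds the B–C unit. Compound 2 serves a second time, now as the ring B aldehyde.

14 to 11 and 12: the O–CH2 bond on ring C is cut. The forward step needs the ring C phenol free and nothing else nucleophilic.

11 to 9 and 10 (key step): the C3a–C3 bond and the CH2–O bond are cut. This removes the ring and the C3 stereocentre in one step and leaves an acyclic ether with one stereocentre. The aminooxy group is kept afterwards as the protecting group of the C3 hydroxymethyl group, so no separate protection is needed. The forward step needs ring closure before the aryl radical is captured, and trans selectivity from C2. The precursor carries the ring D formyl group as an acetal. A free formyl group would be open to ketyl and hydride chemistry in the radical step and would make the ring D aryloxide a good leaving group at an ionisable doubly activated benzylic carbon, and it has to be masked before the aldol steps in any case.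

9 to 5 and 7: the C2–O bond is cut. A catalytic, enantioselective branched allylic etherification creates C2 from two achiral partners. The hindered 2,6-disubstituted aryloxide must attack the substituted allyl terminus, and the product must not re-ionise.

5 to 4 to 3 to 2 to 1, 7 to 6, and 23 to 22: these are protection, two-carbon homologation, reduction and activation steps that lead back to the three commercial hydroxybenzaldehydes.

## Other disconnections considered

Alternative 1: The cut goes through both benzylic C–O bonds and the two C–H bonds at the aryloxy carbons, back to the bis(Z-enol ether) A1 on a finished phenylcoumaran. In the forward step a chiral terpene-derived monoalkylborane adds H and B syn to each enol ether, with boron at the benzylic carbon, and oxidation with retention gives the bis(erythro alcohol) A2. Syn addition to a Z enol ether maps directly onto the erythro pair. In its favour, four stereocentres are set in one operation with no auxiliary and no inversion; on step economy for the side chains this is better than the chosen plan, which spends four operations per unit. Against it here, A1 needs two geometrically pure Z aryl enol ethers, which are hard to make. The intermediate boranes have an aryloxy group β to boron and can collapse by β-elimination. Reagent control on aryl-substituted trisubstituted alkenes is not dependably high, and with two reacting sites any shortfall appears as diastereomers. On structure, this alternative leaves C2/C3 of the dihydrofuran unsolved, so it complements the chosen key step and does not replace it. On mechanism, the chosen aldol and SN2 inversion have closer precedent on this substrate class, while the hydroboration is shorter with a weaker stereochemical guarantee.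

Alternative 2: The cut is the C2–O bond of the dihydrofuran, back to the diol A3, used as either carbinol epimer with the future C3 centre already set. Mild acid would ionise both epimers to the same para-quinone methide A4, and the ortho phenol of ring D would add to its exocyclic carbon (5-exo-trig) to give the trans phenylcoumaran A5. In its favour, the step is stereoconvergent and reversible, so the trans ring is reached under thermodynamic as well as kinetic preference; on trans selectivity it is expected to be the equal of the radical closure or better. It also uses no tin and needs no protecting group on the ring C phenol at that stage, which is better than the chosen plan. Against it here, the absolute configuration of C3 has to come from an earlier asymmetric C–C bond formation, so the problem is moved and not removed. Two free phenols must be carried, the quinone methide can be captured by other nucleophiles, and A5 leaves the hydroxymethyl group free, so it needs a protecting group before the side chains are built. Step economy is about equal: what is saved on ring C protection is spent on making A3 and on capping the alcohol. Mechanistically it is an ionic closure against a kinetic radical closure.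

Alternative 3: The cut is the C2–C3 bond, back to the aryldiazoacetate A6, which is made by a simple Williamson benzylation and diazo transfer. A chiral dirhodium tetracarboxylate (divalent rhodium) would form a donor/acceptor carbene that inserts into the benzylic ether C–H bond, closing the five-membered ring; alkoxide base would then epimerise C3 to give the trans ester A7. In its favour, the step is catalytic and enantioselective with direct precedent on 2-aryl-2,3-dihydrobenzofuran-3-carboxylates. On precedent for the asymmetric step it is the equal of the chosen iridium and radical pair, and its ether precursor is easier to make than the branched allyl ether, which is better. Against it here, a diazo compound must be handled. The epimerisation passes through an ester enolate whose β-leaving group is the ring oxygen, so ring opening and reclosure could scramble C2. A7 also needs reduction to the alcohol and then a protecting group, whereas the chosen product has the oxygen at the right oxidation level and already masked. Step economy is about equal, perhaps one step longer for the alternative. Mechanistically one catalyst sets C2 and base sets C3, whereas the chosen plan sets C2 by catalysis and C3 by substrate control.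

Key step: step 7

Assumption: the (Ra,Rc,Rc) phosphoramidite is taken to give the (R) ether 9, the sense it shows with simple (E)-cinnamyl carbonates and aryloxides; if the sense proves opposite, the antipodal ligand is used.

Abbreviations in names: TBS = tert-butyldimethylsilyl. Xc = (4R)-4-benzyl-2-oxo-1,3-oxazolidin-3-yl. DHB = (2R,3S)-5-(5,5-dimethyl-1,3-dioxan-2-yl)-7-methoxy-3-[(2,2,6,6-tetramethylpiperidin-1-yl)oxymethyl]-2,3-dihydro-1-benzofuran-2-yl. DOX = (4R,5S)-5-[4-(DHB)-2,6-dimethoxyphenoxy]-2,2-dimethyl-1,3-dioxan-4-yl. The stereodescriptors were re-derived from the structures: the open ether is R at the future C2, the ring is (2R,3S) and trans, and both glycerol units are (1R,2S), erythro.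

Step 1
Reactants: 1 syringaldehyde
Product: 2 4-(TBS-oxy)-3,5-dimethoxybenzaldehyde
Conditions: TBSCl, imidazole, DMF, rt
Reagents that add atoms: tert-butyldimethylsilyl chloride, CC(C)(C)[Si](C)(C)Cl
Why: Silyl ether formation on the hindered phenol; the aryl TBS ether survives ylide, hydride, aryloxide and radical conditions and is removed by fluoride. Compound 2 is used twice, as the source of ring C and as the ring B aldehyde.

Step 2
Reactants: 2 4-(TBS-oxy)-3,5-dimethoxybenzaldehyde
Product: 3 ethyl (E)-3-[4-(TBS-oxy)-3,5-dimethoxyphenyl]prop-2-enoate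
Conditions: Ph3P=CHCO2Et, toluene, 80 °C
Reagents that add atoms: ethyl (triphenylphosphoranylidene)acetate, CCOC(=O)C=P(c1ccccc1)(c1ccccc1)c1ccccc1
Why: Wittig olefination with a stabilised ylide gives the E cinnamate under neutral conditions, which spares the aryl silyl ether.

Step 3
Reactants: 3 ethyl (E)-3-[4-(TBS-oxy)-3,5-dimethoxyphenyl]prop-2-enoate
Product: 4 (E)-3-[4-(TBS-oxy)-3,5-dimethoxyphenyl]prop-2-en-1-ol
Conditions: i-Bu2AlH (DIBAL-H), CH2Cl2, –78 °C; aq. potassium sodium tartrate
Reagents that add atoms: none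
Why: 1,2-Reduction of the conjugated ester to the allylic alcohol with an aluminium hydride; the alkene and the silyl ether are untouched at low temperature.

Step 4
Reactants: 4 (E)-3-[4-(TBS-oxy)-3,5-dimethoxyphenyl]prop-2-en-1-ol
Product: 5 (E)-3-[4-(TBS-oxy)-3,5-dimethoxyphenyl]prop-2-en-1-yl methyl carbonate
Conditions: ClCO2Me, pyridine, CH2Cl2, 0 °C
Reagents that add atoms: methyl chloroformate, COC(=O)Cl
Why: O-Acylation to the allylic carbonate provides the leaving group for allyl-metal formation; it ionises with loss of CO2 and methoxide.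

Step 5
Reactants: 6 5-iodovanillin
Product: 7 4-(5,5-dimethyl-1,3-dioxan-2-yl)-2-iodo-6-methoxyphenol
Conditions: 2,2-dimethylpropane-1,3-diol, PPTS (cat.), toluene, reflux, azeotropic removal of water; Et3N quench
Reagents that add atoms: 2,2-dimethylpropane-1,3-diol, OCC(C)(C)CO
Why: Acid-catalysed acetalisation; the neopentyl acetal withstands base, hydride, boron triflate and mild acid and is cleaved by aqueous acid at the end. Masking the formyl group now makes the aryloxide a better nucleophile and a poorer leaving group for step 6 and removes a reducible group from the radical step.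

Step 6
Reactants: 5 (E)-3-[4-(TBS-oxy)-3,5-dimethoxyphenyl]prop-2-en-1-yl methyl carbonate; 7 4-(5,5-dimethyl-1,3-dioxan-2-yl)-2-iodo-6-methoxyphenol
Product: 9 2-{4-[(1R)-1-(4-TBS-oxy-3,5-dimethoxyphenyl)prop-2-en-1-yloxy]-3-iodo-5-methoxyphenyl}-5,5-dimethyl-1,3-dioxane, via lithium aryloxide 8 (not isolated)
Conditions: 7, LiN(SiMe3)2, THF, 0 °C; then 5, [Ir(cod)Cl]2 (2 mol%), (Ra,Rc,Rc)-O,O'-(1,1'-binaphthalene-2,2'-diyl) N,N-bis(1-phenylethyl)phosphoramidite (4 mol%, pre-activated with n-PrNH2), THF, rt
Reagents that add atoms: none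
Why: Iridium-catalysed asymmetric allylic etherification: the cyclometalated monovalent iridium phosphoramidite complex ionises 5 to an allyl complex and the aryloxide 8 attacks the aryl-substituted terminus, giving the branched ether and creating C2 (R) under ligand control. The acetal keeps the aryloxide electron-rich, which works against re-ionisation of the product and loss of enantiomeric purity.

Step 7
Reactants: 9 2-{4-[(1R)-1-(4-TBS-oxy-3,5-dimethoxyphenyl)prop-2-en-1-yloxy]-3-iodo-5-methoxyphenyl}-5,5-dimethyl-1,3-dioxane; 10 TEMPO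
Product: 11 (2R,3S)-2-(4-TBS-oxy-3,5-dimethoxyphenyl)-5-(5,5-dimethyl-1,3-dioxan-2-yl)-7-methoxy-3-[(2,2,6,6-tetramethylpiperidin-1-yl)oxymethyl]-2,3-dihydro-1-benzofuran
Conditions: Bu3SnH (added in portions), 10 (excess, added in portions), toluene, 70 °C; aq. KF work-up
Reagents that add atoms: none
Why: Tributylstannyl radicals, formed when TEMPO abstracts hydrogen from Bu3SnH, abstract iodine from 9 and give an aryl radical at the ring D carbon ortho to the ether oxygen. This radical adds to the internal carbon of the vinyl group in a 5-exo-trig closure (ring atoms C3a, C7a, O1, C2, C3), which for 2-(allyloxy)phenyl radicals is faster than capture by the stannane or the nitroxide at the concentrations used. The primary radical so formed is not stabilised and couples with TEMPO at a near diffusion-controlled rate, far faster than hydrogen transfer from Bu3SnH, so a CH2–O bond is formed and not a methyl group. The closest known reaction type is the tin hydride/TEMPO aryl radical–alkene cyclisation with nitroxide trapping that converts 2-iodoaryl allyl amines and ethers into 3-(oxymethyl)indolines and 2,3-dihydrobenzofurans. The new stereocentre C3 is set in the C–C bond-forming step by the existing C2 centre: in the chair-like transition state the ring C aryl group lies pseudo-equatorial and the alkene terminus turns away from it, which puts the CH2 group trans to the aryl group and gives (2R,3S). C2 is not touched, since no bond to it is made or broken. The step needs selective iodine abstraction and trans selectivity; the first is secured by the weak aryl C–I bond and by the formyl group being an acetal, the second by the size of the aryl group next to the reacting alkene.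

Step 8
Reactants: 11 (2R,3S)-2-(4-TBS-oxy-3,5-dimethoxyphenyl)-5-(5,5-dimethyl-1,3-dioxan-2-yl)-7-methoxy-3-[(2,2,6,6-tetramethylpiperidin-1-yl)oxymethyl]-2,3-dihydro-1-benzofuran; 12 (R)-4-benzyl-3-(chloroacetyl)oxazolidin-2-one
Product: 14 2-[4-(DHB)-2,6-dimethoxyphenoxy]-1-(Xc)ethanone, via tetrabutylammonium aryloxide 13 (not isolated)
Conditions: TBAF (1.05 equiv), THF, 0 °C; then 12, 0 °C to rt
Reagents that add atoms: none
Why: Fluoride cleaves the aryl silyl ether and the aryloxide 13 is alkylated in the same flask at the activated CH2Cl carbon of 12 (Williamson ether synthesis). Attack at the imide carbonyl is reversible and unproductive, attack at carbon is not; the aminooxy group stays as the protecting group of the C3 hydroxymethyl group.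

Step 9
Reactants: 14 2-[4-(DHB)-2,6-dimethoxyphenoxy]-1-(Xc)ethanone; 2 4-(TBS-oxy)-3,5-dimethoxybenzaldehyde
Product: 16 (2R,3S)-2-[4-(DHB)-2,6-dimethoxyphenoxy]-3-hydroxy-3-(4-TBS-oxy-3,5-dimethoxyphenyl)-1-(Xc)propan-1-one, via dibutylboron enolate 15 (not isolated)
Conditions: Bu2BOTf, i-Pr2NEt, CH2Cl2, –78 to 0 °C; then 2, –78 to 0 °C; pH 7 buffer, MeOH, H2O2, 0 °C
Reagents that add atoms: none
Why: Evans syn aldol: soft enolisation gives the Z boron enolate 15, which reacts with 2 through a closed chair-like transition state on the face away from the benzyl group of the (R) auxiliary. This sets the aryloxy carbon (R in the imide, S after reduction) and the carbinol carbon (S) as the syn, threo pair; auxiliary control is required because the nearest resident stereocentre lies beyond ring C.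

Step 10
Reactants: 16 (2R,3S)-2-[4-(DHB)-2,6-dimethoxyphenoxy]-3-hydroxy-3-(4-TBS-oxy-3,5-dimethoxyphenyl)-1-(Xc)propan-1-one
Product: 17 (1R,2R)-2-[4-(DHB)-2,6-dimethoxyphenoxy]-3-oxo-1-(4-TBS-oxy-3,5-dimethoxyphenyl)-3-(Xc)propyl 4-nitrobenzoate
Conditions: PPh3, DIAD, 4-nitrobenzoic acid, THF, 0 °C to rt
Reagents that add atoms: 4-nitrobenzoic acid, O=C(O)c1ccc(cc1)[N+](=O)[O-]
Why: Mitsunobu esterification with SN2 inversion at the benzylic carbinol turns the threo adduct into the erythro series. The flanking aryloxy and acyl groups disfavour ionisation at the benzylic carbon, and the acidic 4-nitrobenzoic acid suits a hindered secondary alcohol.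

Step 11
Reactants: 17 (1R,2R)-2-[4-(DHB)-2,6-dimethoxyphenoxy]-3-oxo-1-(4-TBS-oxy-3,5-dimethoxyphenyl)-3-(Xc)propyl 4-nitrobenzoate
Product: 18 (1R,2S)-2-[4-(DHB)-2,6-dimethoxyphenoxy]-1-(4-TBS-oxy-3,5-dimethoxyphenyl)propane-1,3-diol
Conditions: LiBH4, MeOH, THF, 0 °C to rt
Reagents that add atoms: none
Why: Hydride reduction of the N-acyl oxazolidinone to the primary alcohol releases the auxiliary, and the same reagent cleaves the 4-nitrobenzoate, so the erythro diol is revealed in one operation. The aryl silyl ether stays on, so no phenoxide is formed para to a benzylic ester.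

Step 12
Reactants: 18 (1R,2S)-2-[4-(DHB)-2,6-dimethoxyphenoxy]-1-(4-TBS-oxy-3,5-dimethoxyphenyl)propane-1,3-diol
Product: 19 (4R,5S)-5-[4-(DHB)-2,6-dimethoxyphenoxy]-4-(4-TBS-oxy-3,5-dimethoxyphenyl)-2,2-dimethyl-1,3-dioxane
Conditions: Me2C(OMe)2, PPTS (cat.), CH2Cl2, rt; Et3N quench
Reagents that add atoms: 2,2-dimethoxypropane, COC(C)(C)OC
Why: Acid-catalysed transacetalisation gives the acetonide, which keeps the diol out of the boron triflate and Mitsunobu steps that follow. The erythro diol gives the 4,5-trans dioxane with both substituents equatorial, and the neopentyl acetal on ring D is not exchanged by the mild catalyst.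

Step 13
Reactants: 19 (4R,5S)-5-[4-(DHB)-2,6-dimethoxyphenoxy]-4-(4-TBS-oxy-3,5-dimethoxyphenyl)-2,2-dimethyl-1,3-dioxane; 12 (R)-4-benzyl-3-(chloroacetyl)oxazolidin-2-one
Product: 21 2-[4-(DOX)-2,6-dimethoxyphenoxy]-1-(Xc)ethanone, via tetrabutylammonium aryloxide 20 (not isolated)
Conditions: TBAF (1.05 equiv), THF, 0 °C; then 12, 0 °C to rt
Reagents that add atoms: none
Why: Fluoride desilylation followed by Williamson alkylation of the ring B aryloxide 20 in the same flask, as in step 8. The benzylic oxygen para to the aryloxide is an acetal oxygen and a poor leaving group, so no quinone methide forms.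

Step 14
Reactants: 22 vanillin
Product: 23 4-(TBS-oxy)-3-methoxybenzaldehyde
Conditions: TBSCl, imidazole, DMF, rt
Reagents that add atoms: tert-butyldimethylsilyl chloride, CC(C)(C)[Si](C)(C)Cl
Why: Silyl ether formation; a silyl ether is preferred to an ester on ring A because an ester would be cleaved in step 17 while a benzylic ester is still in place, which would open a quinone methide pathway.

Step 15
Reactants: 21 2-[4-(DOX)-2,6-dimethoxyphenoxy]-1-(Xc)ethanone; 23 4-(TBS-oxy)-3-methoxybenzaldehyde
Product: 25 (2R,3S)-2-[4-(DOX)-2,6-dimethoxyphenoxy]-3-hydroxy-3-(4-TBS-oxy-3-methoxyphenyl)-1-(Xc)propan-1-one, via dibutylboron enolate 24 (not isolated)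
Conditions: Bu2BOTf, i-Pr2NEt, CH2Cl2, –78 to 0 °C; then 23, –78 to 0 °C; pH 7 buffer, MeOH, H2O2, 0 °C
Reagents that add atoms: none
Why: Evans syn aldol as in step 9; the (R) auxiliary again fixes both new centres (threo pair) independently of the six-atom-distant stereocentres already present. The acetonide and both acetals tolerate the amine-buffered boron triflate.

Step 16
Reactants: 25 (2R,3S)-2-[4-(DOX)-2,6-dimethoxyphenoxy]-3-hydroxy-3-(4-TBS-oxy-3-methoxyphenyl)-1-(Xc)propan-1-one
Product: 26 (1R,2R)-2-[4-(DOX)-2,6-dimethoxyphenoxy]-3-oxo-1-(4-TBS-oxy-3-methoxyphenyl)-3-(Xc)propyl 4-nitrobenzoate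
Conditions: PPh3, DIAD, 4-nitrobenzoic acid, THF, 0 °C to rt
Reagents that add atoms: 4-nitrobenzoic acid, O=C(O)c1ccc(cc1)[N+](=O)[O-]
Why: Mitsunobu inversion of the benzylic carbinol as in step 10, converting threo into erythro; the only free hydroxyl group in 25 is the one to be inverted.

Step 17
Reactants: 26 (1R,2R)-2-[4-(DOX)-2,6-dimethoxyphenoxy]-3-oxo-1-(4-TBS-oxy-3-methoxyphenyl)-3-(Xc)propyl 4-nitrobenzoate
Product: 27 (1R,2S)-2-[4-(DOX)-2,6-dimethoxyphenoxy]-1-(4-TBS-oxy-3-methoxyphenyl)propane-1,3-diol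
Conditions: LiBH4, MeOH, THF, 0 °C to rt
Reagents that add atoms: none
Why: Reductive removal of the auxiliary and of the 4-nitrobenzoate as in step 11 gives the second erythro diol; acetals, acetonide, silyl ether and the N–O bond are inert to borohydride.

Step 18
Reactants: 27 (1R,2S)-2-[4-(DOX)-2,6-dimethoxyphenoxy]-1-(4-TBS-oxy-3-methoxyphenyl)propane-1,3-diol
Product: 28 (1R,2S)-2-[4-(DOX)-2,6-dimethoxyphenoxy]-1-(4-hydroxy-3-methoxyphenyl)propane-1,3-diol
Conditions: TBAF, AcOH, THF, 0 °C
Reagents that add atoms: none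
Why: Fluoride desilylation of the ring A aryl silyl ether, buffered so that the phenolate is protonated as it forms. The benzylic oxygen para to it is now a free hydroxyl group, a poor leaving group, so the phenol is safe.

Step 19
Reactants: 28 (1R,2S)-2-[4-(DOX)-2,6-dimethoxyphenoxy]-1-(4-hydroxy-3-methoxyphenyl)propane-1,3-diol
Product: 30 (2R,3S)-2-{4-[(1R,2S)-1-{4-[(1R,2S)-1,3-dihydroxy-1-(4-hydroxy-3-methoxyphenyl)propan-2-yl]oxy-3,5-dimethoxyphenyl}-1,3-dihydroxypropan-2-yl]oxy-3,5-dimethoxyphenyl}-3-(hydroxymethyl)-7-methoxy-2,3-dihydro-1-benzofuran-5-carbaldehyde, via hydroxymethyl bis-acetal 29 (not isolated)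
Conditions: Zn dust, AcOH/THF (3:1), rt; filter; then H2O, 45 °C
Reagents that add atoms: water, O
Why: Zinc in acetic acid reduces the N–O bond of the alkoxyamine and frees the C3 hydroxymethyl group while the formyl group is still an acetal (29). Water then hydrolyses the ring D acetal, which is activated by the para oxygen, and the acetonide; removing the zinc before the hydrolysis keeps the aldehyde away from the metal.

Step 20
Reactants: 30 the aldehyde of step 19
Product: 31 (E)-3-[(2R,3S)-2-{4-[(1R,2S)-1-{4-[(1R,2S)-1,3-dihydroxy-1-(4-hydroxy-3-methoxyphenyl)propan-2-yl]oxy-3,5-dimethoxyphenyl}-1,3-dihydroxypropan-2-yl]oxy-3,5-dimethoxyphenyl}-3-(hydroxymethyl)-7-methoxy-2,3-dihydro-1-benzofuran-5-yl]prop-2-enal (target)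
Conditions: Ph3P=CHCHO (small excess), 1,4-dioxane, 80 °C
Reagents that add atoms: (triphenylphosphoranylidene)acetaldehyde, O=CC=P(c1ccccc1)(c1ccccc1)c1ccccc1
Why: Wittig olefination with the stabilised formyl ylide gives the E enal. The ylide is too weakly basic to deprotonate the phenol or the alcohols, so no protection is needed, and only a small excess is used so that the enal is not homologated again.

Compound list

1 | syringaldehyde (4-hydroxy-3,5-dimethoxybenzaldehyde) | COc1cc(C=O)cc(OC)c1O | starting material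
2 | 4-(TBS-oxy)-3,5-dimethoxybenzaldehyde | COc1cc(C=O)cc(OC)c1O[Si](C)(C)C(C)(C)C | intermediate
3 | ethyl (E)-3-[4-(TBS-oxy)-3,5-dimethoxyphenyl]prop-2-enoate | CCOC(=O)/C=C/c1cc(OC)c(O[Si](C)(C)C(C)(C)C)c(OC)c1 | intermediate
4 | (E)-3-[4-(TBS-oxy)-3,5-dimethoxyphenyl]prop-2-en-1-ol | OC/C=C/c1cc(OC)c(O[Si](C)(C)C(C)(C)C)c(OC)c1 | intermediate
5 | (E)-3-[4-(TBS-oxy)-3,5-dimethoxyphenyl]prop-2-en-1-yl methyl carbonate | COC(=O)OC/C=C/c1cc(OC)c(O[Si](C)(C)C(C)(C)C)c(OC)c1 | intermediate
6 | 5-iodovanillin (4-hydroxy-3-iodo-5-methoxybenzaldehyde) | COc1cc(C=O)cc(I)c1O | starting material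
7 | 4-(5,5-dimethyl-1,3-dioxan-2-yl)-2-iodo-6-methoxyphenol | COc1cc(C2OCC(C)(C)CO2)cc(I)c1O | intermediate
8 | lithium 4-(5,5-dimethyl-1,3-dioxan-2-yl)-2-iodo-6-methoxyphenolate | COc1cc(C2OCC(C)(C)CO2)cc(I)c1[O-].[Li+] | intermediate
9 | 2-{4-[(1R)-1-(4-TBS-oxy-3,5-dimethoxyphenyl)prop-2-en-1-yloxy]-3-iodo-5-methoxyphenyl}-5,5-dimethyl-1,3-dioxane | COc1cc([C@@H](C=C)Oc2c(I)cc(C3OCC(C)(C)CO3)cc2OC)cc(OC)c1O[Si](C)(C)C(C)(C)C | intermediate
10 | TEMPO (2,2,6,6-tetramethylpiperidin-1-oxyl) | CC1(C)CCCC(C)(C)N1[O] | starting material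
11 | (2R,3S)-2-(4-TBS-oxy-3,5-dimethoxyphenyl)-5-(5,5-dimethyl-1,3-dioxan-2-yl)-7-methoxy-3-[(2,2,6,6-tetramethylpiperidin-1-yl)oxymethyl]-2,3-dihydro-1-benzofuran | COc1cc([C@@H]2Oc3c(OC)cc(C4OCC(C)(C)CO4)cc3[C@H]2CON5C(C)(C)CCCC5(C)C)cc(OC)c1O[Si](C)(C)C(C)(C)C | intermediate
12 | (R)-4-benzyl-3-(chloroacetyl)oxazolidin-2-one | O=C(CCl)N1[C@H](Cc2ccccc2)COC1=O | starting material
13 | tetrabutylammonium 4-(DHB)-2,6-dimethoxyphenolate | COc1cc([C@@H]2Oc3c(OC)cc(C4OCC(C)(C)CO4)cc3[C@H]2CON5C(C)(C)CCCC5(C)C)cc(OC)c1[O-].CCCC[N+](CCCC)(CCCC)CCCC | intermediate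
14 | 2-[4-(DHB)-2,6-dimethoxyphenoxy]-1-(Xc)ethanone | COc1cc([C@@H]2Oc3c(OC)cc(C4OCC(C)(C)CO4)cc3[C@H]2CON5C(C)(C)CCCC5(C)C)cc(OC)c1OCC(=O)N2[C@H](Cc3ccccc3)COC2=O | intermediate
15 | (Z)-dibutylboron enolate of 14 (aryloxy group cis to the boryloxy group) | COc1cc([C@@H]2Oc3c(OC)cc(C4OCC(C)(C)CO4)cc3[C@H]2CON5C(C)(C)CCCC5(C)C)cc(OC)c1O/C=C(\OB(CCCC)CCCC)N2[C@H](Cc3ccccc3)COC2=O | intermediate
16 | (2R,3S)-2-[4-(DHB)-2,6-dimethoxyphenoxy]-3-hydroxy-3-(4-TBS-oxy-3,5-dimethoxyphenyl)-1-(Xc)propan-1-one (threo) | COc1cc([C@@H]2Oc3c(OC)cc(C4OCC(C)(C)CO4)cc3[C@H]2CON5C(C)(C)CCCC5(C)C)cc(OC)c1O[C@H]([C@@H](O)c2cc(OC)c(O[Si](C)(C)C(C)(C)C)c(OC)c2)C(=O)N2[C@H](Cc3ccccc3)COC2=O | intermediate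
17 | (1R,2R)-2-[4-(DHB)-2,6-dimethoxyphenoxy]-3-oxo-1-(4-TBS-oxy-3,5-dimethoxyphenyl)-3-(Xc)propyl 4-nitrobenzoate | COc1cc([C@@H]2Oc3c(OC)cc(C4OCC(C)(C)CO4)cc3[C@H]2CON5C(C)(C)CCCC5(C)C)cc(OC)c1O[C@H]([C@H](OC(=O)c2ccc(cc2)[N+](=O)[O-])c2cc(OC)c(O[Si](C)(C)C(C)(C)C)c(OC)c2)C(=O)N2[C@H](Cc3ccccc3)COC2=O | intermediate
18 | (1R,2S)-2-[4-(DHB)-2,6-dimethoxyphenoxy]-1-(4-TBS-oxy-3,5-dimethoxyphenyl)propane-1,3-diol (erythro) | COc1cc([C@@H]2Oc3c(OC)cc(C4OCC(C)(C)CO4)cc3[C@H]2CON5C(C)(C)CCCC5(C)C)cc(OC)c1O[C@H]([C@H](O)c2cc(OC)c(O[Si](C)(C)C(C)(C)C)c(OC)c2)CO | intermediate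
19 | (4R,5S)-5-[4-(DHB)-2,6-dimethoxyphenoxy]-4-(4-TBS-oxy-3,5-dimethoxyphenyl)-2,2-dimethyl-1,3-dioxane | COc1cc([C@@H]2Oc3c(OC)cc(C4OCC(C)(C)CO4)cc3[C@H]2CON5C(C)(C)CCCC5(C)C)cc(OC)c1O[C@@H]2[C@@H](c3cc(OC)c(O[Si](C)(C)C(C)(C)C)c(OC)c3)OC(C)(C)OC2 | intermediate
20 | tetrabutylammonium 4-(DOX)-2,6-dimethoxyphenolate | COc1cc([C@@H]2Oc3c(OC)cc(C4OCC(C)(C)CO4)cc3[C@H]2CON5C(C)(C)CCCC5(C)C)cc(OC)c1O[C@@H]2[C@@H](c3cc(OC)c([O-])c(OC)c3)OC(C)(C)OC2.CCCC[N+](CCCC)(CCCC)CCCC | intermediate
21 | 2-[4-(DOX)-2,6-dimethoxyphenoxy]-1-(Xc)ethanone | COc1cc([C@@H]2Oc3c(OC)cc(C4OCC(C)(C)CO4)cc3[C@H]2CON5C(C)(C)CCCC5(C)C)cc(OC)c1O[C@@H]2[C@@H](c3cc(OC)c(OCC(=O)N4[C@H](Cc5ccccc5)COC4=O)c(OC)c3)OC(C)(C)OC2 | intermediate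
22 | vanillin (4-hydroxy-3-methoxybenzaldehyde) | COc1cc(C=O)ccc1O | starting material
23 | 4-(TBS-oxy)-3-methoxybenzaldehyde | COc1cc(C=O)ccc1O[Si](C)(C)C(C)(C)C | intermediate
24 | (Z)-dibutylboron enolate of 21 (aryloxy group cis to the boryloxy group) | COc1cc([C@@H]2Oc3c(OC)cc(C4OCC(C)(C)CO4)cc3[C@H]2CON5C(C)(C)CCCC5(C)C)cc(OC)c1O[C@@H]2[C@@H](c3cc(OC)c(O/C=C(\OB(CCCC)CCCC)N4[C@H](Cc5ccccc5)COC4=O)c(OC)c3)OC(C)(C)OC2 | intermediate
25 | (2R,3S)-2-[4-(DOX)-2,6-dimethoxyphenoxy]-3-hydroxy-3-(4-TBS-oxy-3-methoxyphenyl)-1-(Xc)propan-1-one (threo) | COc1cc([C@@H]2Oc3c(OC)cc(C4OCC(C)(C)CO4)cc3[C@H]2CON5C(C)(C)CCCC5(C)C)cc(OC)c1O[C@@H]2[C@@H](c3cc(OC)c(O[C@H]([C@@H](O)c4ccc(O[Si](C)(C)C(C)(C)C)c(OC)c4)C(=O)N4[C@H](Cc5ccccc5)COC4=O)c(OC)c3)OC(C)(C)OC2 | intermediate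
26 | (1R,2R)-2-[4-(DOX)-2,6-dimethoxyphenoxy]-3-oxo-1-(4-TBS-oxy-3-methoxyphenyl)-3-(Xc)propyl 4-nitrobenzoate | COc1cc([C@@H]2Oc3c(OC)cc(C4OCC(C)(C)CO4)cc3[C@H]2CON5C(C)(C)CCCC5(C)C)cc(OC)c1O[C@@H]2[C@@H](c3cc(OC)c(O[C@H]([C@H](OC(=O)c4ccc(cc4)[N+](=O)[O-])c4ccc(O[Si](C)(C)C(C)(C)C)c(OC)c4)C(=O)N4[C@H](Cc5ccccc5)COC4=O)c(OC)c3)OC(C)(C)OC2 | intermediate
27 | (1R,2S)-2-[4-(DOX)-2,6-dimethoxyphenoxy]-1-(4-TBS-oxy-3-methoxyphenyl)propane-1,3-diol (erythro) | COc1cc([C@@H]2Oc3c(OC)cc(C4OCC(C)(C)CO4)cc3[C@H]2CON5C(C)(C)CCCC5(C)C)cc(OC)c1O[C@@H]2[C@@H](c3cc(OC)c(O[C@H]([C@H](O)c4ccc(O[Si](C)(C)C(C)(C)C)c(OC)c4)CO)c(OC)c3)OC(C)(C)OC2 | intermediate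
28 | (1R,2S)-2-[4-(DOX)-2,6-dimethoxyphenoxy]-1-(4-hydroxy-3-methoxyphenyl)propane-1,3-diol | COc1cc([C@@H]2Oc3c(OC)cc(C4OCC(C)(C)CO4)cc3[C@H]2CON5C(C)(C)CCCC5(C)C)cc(OC)c1O[C@@H]2[C@@H](c3cc(OC)c(O[C@H]([C@H](O)c4ccc(O)c(OC)c4)CO)c(OC)c3)OC(C)(C)OC2 | intermediate
29 | analogue of 28 in which the piperidinyloxymethyl group at C3 is a hydroxymethyl group (acetal and acetonide intact) | COc1cc([C@@H]2Oc3c(OC)cc(C4OCC(C)(C)CO4)cc3[C@H]2CO)cc(OC)c1O[C@@H]2[C@@H](c3cc(OC)c(O[C@H]([C@H](O)c4ccc(O)c(OC)c4)CO)c(OC)c3)OC(C)(C)OC2 | intermediate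
30 | (2R,3S)-2-{4-[(1R,2S)-1-{4-[(1R,2S)-1,3-dihydroxy-1-(4-hydroxy-3-methoxyphenyl)propan-2-yl]oxy-3,5-dimethoxyphenyl}-1,3-dihydroxypropan-2-yl]oxy-3,5-dimethoxyphenyl}-3-(hydroxymethyl)-7-methoxy-2,3-dihydro-1-benzofuran-5-carbaldehyde | COc1cc([C@@H]2Oc3c(OC)cc(C=O)cc3[C@H]2CO)cc(OC)c1O[C@H]([C@H](O)c2cc(OC)c(O[C@H]([C@H](O)c3ccc(O)c(OC)c3)CO)c(OC)c2)CO | intermediate
31 | (E)-3-[(2R,3S)-2-{4-[(1R,2S)-1-{4-[(1R,2S)-1,3-dihydroxy-1-(4-hydroxy-3-methoxyphenyl)propan-2-yl]oxy-3,5-dimethoxyphenyl}-1,3-dihydroxypropan-2-yl]oxy-3,5-dimethoxyphenyl}-3-(hydroxymethyl)-7-methoxy-2,3-dihydro-1-benzofuran-5-yl]prop-2-enal | COc1cc([C@@H](O)[C@H](CO)Oc2c(OC)cc([C@@H](O)[C@H](CO)Oc3c(OC)cc([C@@H]4Oc5c(OC)cc(/C=C/C=O)cc5[C@H]4CO)cc3OC)cc2OC)ccc1O | target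

Total step count: 20. Longest linear sequence: 18 steps (steps 1–4, 6–13 and 15–20, from 1); steps 5 and 14 are side branches.

Steps least certain to work

Step 7 (key step). The stannyl radicals may be intercepted by the nitroxide faster than they abstract iodine from a hindered, electron-rich aryl iodide, so that radical generation stalls, and facial discrimination in the ring closure may be incomplete, giving some cis isomer. Fallback: from 9, the same aryl radical cyclisation is run with Bu3SnH under dry air, so that oxygen captures the primary radical, followed by PPh3 to reduce the hydroperoxide. This should give the trans hydroxymethyl dihydrobenzofuran F1. Appel iodination (PPh3, I2, imidazole) gives the iodomethyl compound F2, and O-alkylation of TEMPO-Na (from 1-hydroxy-2,2,6,6-tetramethylpiperidine and NaH, THF) by F2 returns to 11.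

Step 6. The hindered 2,6-disubstituted aryloxide may attack the unsubstituted allyl terminus (linear ether), and the catalyst may re-ionise the branched ether with loss of enantiomeric purity. Fallback: from 2, addition of CH2=CHMgBr gives the racemic allylic alcohol F3. Lipase resolution (Candida antarctica lipase B, vinyl acetate) leaves the (S)-alcohol F4 and converts its antipode into the (R)-acetate F5, which is separated. Mitsunobu etherification of F4 with 7 (PPh3, DIAD, toluene, 0 °C) proceeds with inversion and returns to 9.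

Step 10 (step 16 repeats the operation). The activated alkoxyphosphonium intermediate may undergo β-elimination toward the α-aryloxy acrylimide, or ionise in part at the benzylic carbon with loss of stereospecificity. Fallback: from 16, LiBH4 removes the auxiliary first and gives the threo diol F6. Selective acylation of the primary hydroxyl group (PivCl, pyridine, 0 °C) gives the pivalate F7, and Mitsunobu inversion of the now isolated benzylic alcohol with 4-nitrobenzoic acid gives the diester F8. Reductive cleavage of both esters (i-Bu2AlH, CH2Cl2, –78 to 0 °C) returns to 18.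

Step 19. The p-hydroxybenzylic carbinol of the ring A unit may ionise in warm aqueous acetic acid (epimerisation or acetate formation), and the freed formyl group may be reduced if zinc is still present. Fallback: the order of the last unmasking steps is changed. From 27, with the ring A phenol still silylated and its benzylic carbinol therefore less prone to ionise, Zn/AcOH and then water give the silyl-protected aldehyde F9. Buffered fluoride (TBAF, AcOH, THF, 0 °C) then returns to 30.

Step 20. The electron-rich aldehyde may react slowly, and the product enal may be olefinated a second time to the dienal. Fallback: from 30, a Horner–Wadsworth–Emmons reaction (triethyl phosphonoacetate, LiCl, DBU, MeCN) gives the ethyl (E)-cinnamate F10, which cannot be homologated further. Reduction with i-Bu2AlH gives the allylic alcohol F11, and selective allylic oxidation with MnO2 returns to 31.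

Further compounds

F1 | step 7 | [(2R,3S)-2-(4-TBS-oxy-3,5-dimethoxyphenyl)-5-(5,5-dimethyl-1,3-dioxan-2-yl)-7-methoxy-2,3-dihydro-1-benzofuran-3-yl]methanol | COc1cc([C@@H]2Oc3c(OC)cc(C4OCC(C)(C)CO4)cc3[C@H]2CO)cc(OC)c1O[Si](C)(C)C(C)(C)C
F2 | step 7 | (2R,3R)-2-(4-TBS-oxy-3,5-dimethoxyphenyl)-5-(5,5-dimethyl-1,3-dioxan-2-yl)-3-(iodomethyl)-7-methoxy-2,3-dihydro-1-benzofuran (trans) | COc1cc([C@@H]2Oc3c(OC)cc(C4OCC(C)(C)CO4)cc3[C@H]2CI)cc(OC)c1O[Si](C)(C)C(C)(C)C
F3 | step 6 | racemic 1-(4-TBS-oxy-3,5-dimethoxyphenyl)prop-2-en-1-ol | COc1cc(C(O)C=C)cc(OC)c1O[Si](C)(C)C(C)(C)C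
F4 | step 6 | (S)-1-(4-TBS-oxy-3,5-dimethoxyphenyl)prop-2-en-1-ol | COc1cc([C@H](C=C)O)cc(OC)c1O[Si](C)(C)C(C)(C)C
F5 | step 6 | (R)-1-(4-TBS-oxy-3,5-dimethoxyphenyl)prop-2-en-1-yl acetate | COc1cc([C@@H](C=C)OC(C)=O)cc(OC)c1O[Si](C)(C)C(C)(C)C
F6 | step 10 | (1S,2S)-2-[4-(DHB)-2,6-dimethoxyphenoxy]-1-(4-TBS-oxy-3,5-dimethoxyphenyl)propane-1,3-diol (threo) | COc1cc([C@@H]2Oc3c(OC)cc(C4OCC(C)(C)CO4)cc3[C@H]2CON5C(C)(C)CCCC5(C)C)cc(OC)c1O[C@H]([C@@H](O)c2cc(OC)c(O[Si](C)(C)C(C)(C)C)c(OC)c2)CO
F7 | step 10 | (2S,3S)-2-[4-(DHB)-2,6-dimethoxyphenoxy]-3-hydroxy-3-(4-TBS-oxy-3,5-dimethoxyphenyl)propyl pivalate | COc1cc([C@@H]2Oc3c(OC)cc(C4OCC(C)(C)CO4)cc3[C@H]2CON5C(C)(C)CCCC5(C)C)cc(OC)c1O[C@H]([C@@H](O)c2cc(OC)c(O[Si](C)(C)C(C)(C)C)c(OC)c2)COC(=O)C(C)(C)C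
F8 | step 10 | (1R,2S)-2-[4-(DHB)-2,6-dimethoxyphenoxy]-3-(pivaloyloxy)-1-(4-TBS-oxy-3,5-dimethoxyphenyl)propyl 4-nitrobenzoate | COc1cc([C@@H]2Oc3c(OC)cc(C4OCC(C)(C)CO4)cc3[C@H]2CON5C(C)(C)CCCC5(C)C)cc(OC)c1O[C@H]([C@H](OC(=O)c2ccc(cc2)[N+](=O)[O-])c2cc(OC)c(O[Si](C)(C)C(C)(C)C)c(OC)c2)COC(=O)C(C)(C)C
F9 | step 19 | ring A TBS ether of 30 | COc1cc([C@@H]2Oc3c(OC)cc(C=O)cc3[C@H]2CO)cc(OC)c1O[C@H]([C@H](O)c2cc(OC)c(O[C@H]([C@H](O)c3ccc(O[Si](C)(C)C(C)(C)C)c(OC)c3)CO)c(OC)c2)CO
F10 | step 20 | ethyl (E)-prop-2-enoate corresponding to 31 (CO2Et in place of CHO) | COc1cc([C@@H]2Oc3c(OC)cc(/C=C/C(=O)OCC)cc3[C@H]2CO)cc(OC)c1O[C@H]([C@H](O)c2cc(OC)c(O[C@H]([C@H](O)c3ccc(O)c(OC)c3)CO)c(OC)c2)CO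
F11 | step 20 | (E)-prop-2-en-1-ol corresponding to 31 (CH2OH in place of CHO) | COc1cc([C@@H]2Oc3c(OC)cc(/C=C/CO)cc3[C@H]2CO)cc(OC)c1O[C@H]([C@H](O)c2cc(OC)c(O[C@H]([C@H](O)c3ccc(O)c(OC)c3)CO)c(OC)c2)CO
A1 | alternative 1 | bis(Z-enol ether) on the bromo phenylcoumaran | COc1cc(/C=C(\Oc2c(OC)cc(/C=C(\Oc3c(OC)cc([C@@H]4Oc5c(OC)cc(Br)cc5[C@H]4CO[Si](C)(C)C(C)(C)C)cc3OC)CO[Si](C)(C)C(C)(C)C)cc2OC)CO[Si](C)(C)C(C)(C)C)ccc1O[Si](C(C)C)(C(C)C)C(C)C
A2 | alternative 1 | bis(erythro benzylic alcohol) | COc1cc([C@@H](O)[C@H](CO[Si](C)(C)C(C)(C)C)Oc2c(OC)cc([C@@H](O)[C@H](CO[Si](C)(C)C(C)(C)C)Oc3c(OC)cc([C@@H]4Oc5c(OC)cc(Br)cc5[C@H]4CO[Si](C)(C)C(C)(C)C)cc3OC)cc2OC)ccc1O[Si](C(C)C)(C(C)C)C(C)C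
A3 | alternative 2 | (2S)-2-(5-bromo-2-hydroxy-3-methoxyphenyl)-1-(4-hydroxy-3,5-dimethoxyphenyl)propane-1,3-diol, either C1 epimer | COc1cc(C(O)[C@H](CO)c2cc(Br)cc(OC)c2O)cc(OC)c1O
A4 | alternative 2 | para-quinone methide from A3 | COC1=CC(=C[C@H](CO)c2cc(Br)cc(OC)c2O)C=C(OC)C1=O
A5 | alternative 2 | trans phenylcoumaran phenol | COc1cc([C@@H]2Oc3c(OC)cc(Br)cc3[C@H]2CO)cc(OC)c1O
A6 | alternative 3 | methyl 2-[5-bromo-3-methoxy-2-(4-TBS-oxy-3,5-dimethoxybenzyloxy)phenyl]-2-diazoacetate | COC(=O)C(=[N+]=[N-])c1cc(Br)cc(OC)c1OCc1cc(OC)c(O[Si](C)(C)C(C)(C)C)c(OC)c1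
A7 | alternative 3 | trans-2-aryl-2,3-dihydrobenzofuran-3-carboxylate | COc1cc([C@@H]2Oc3c(OC)cc(Br)cc3[C@H]2C(=O)OC)cc(OC)c1O[Si](C)(C)C(C)(C)C
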